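**Retrosynthetic overview**

1. The target comes from a 1,2-shift of the one-carbon bridge C10 from C1 to C11 in a bridged hydroxy mesylate (cyclopentane → cyclobutane, cyclopentene → cyclohexenone).
2. The hydroxy mesylate comes from C–B oxidation and mesylation of an intramolecular Diels–Alder adduct of a 1-siloxy-5,5-disubstituted cyclopentadiene with a tethered (E)-alkenylboronate.
3. The diene comes from a 5,5-disubstituted 3-methylcyclopentenone, made by aldol union (C9–C10) of 3-methylcyclopent-2-enone with a β-silyloxy aldehyde and then C10 methylation; the aldehyde comes from reverse prenylation of propane-1,3-diol (sets C7).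
4. Ring order: cyclopentenone (bought) → norbornene and cycloheptane together (step 8) → cyclobutane and cyclohexenone (step 11).

Assumption: atom labels C1–C11 are the longipinane numbering of the target (C1 = C=O, C2=C3–Me, C4, C5, C6 = CMe2, C7, C8, C9, C10 = C–Me, C11); "10(11→1)-abeo" means the C10–C11 bond is replaced by C10–C1; in step 1 the SEGPHOS enantiomer written is assumed to give the 3R alcohol (its antipode is used if the sense is opposite).

Step 1
Reactants: 1 propane-1,3-diol; 2 3-methylbuta-1,2-diene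
Product: 3 (3R)-4,4-dimethylhex-5-ene-1,3-diol
Conditions: [Ir(cod)Cl]2 (2.5 mol %), (R)-SEGPHOS (5 mol %), 4-cyano-3-nitrobenzoic acid (10 mol %), Cs2CO3 (20 mol %), 1 (3 equiv), PhMe, 60 °C
Reagents that add atoms: none
Why: Iridium-catalysed transfer-hydrogenative reverse prenylation (Krische tert-prenylation): the catalyst dehydrogenates one CH2OH of 1, hydrometalates the allene and adds the prenyl–iridium through its dimethyl terminus to the transient aldehyde under control of the chiral ligand, which sets C7 (R), while excess 1 suppresses double addition.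

Step 2
Reactants: 3 (3R)-4,4-dimethylhex-5-ene-1,3-diol
Product: 4 (3R)-4,4-dimethyl-1,3-bis(triethylsilyloxy)hex-5-ene
Conditions: TESOTf, 2,6-lutidine, CH2Cl2, −78 → 0 °C
Reagents that add atoms: triethylsilyl trifluoromethanesulfonate, CC[Si](CC)(CC)OS(=O)(=O)C(F)(F)F
Why: Standard silylation with a silyl triflate and a hindered base protects both hydroxyls (the secondary one is neopentyl) without touching C7.

Step 3
Reactants: 4 (3R)-4,4-dimethyl-1,3-bis(triethylsilyloxy)hex-5-ene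
Product: 5 (3R)-4,4-dimethyl-3-(triethylsilyloxy)hex-5-enal
Conditions: (COCl)2, DMSO, CH2Cl2, −78 → −30 °C; Et3N, −78 °C → rt
Reagents that add atoms: none
Why: Swern conditions convert a primary triethylsilyl ether directly into the aldehyde (oxidative desilylation) while the hindered secondary TES ether survives, so no separate deprotection is needed and C7 is untouched.

Step 4
Reactants: 6 3-methylcyclopent-2-en-1-one; 5 (3R)-4,4-dimethyl-3-(triethylsilyloxy)hex-5-enal
Product: 8 5-[(1R,3R)-1-hydroxy-4,4-dimethyl-3-(triethylsilyloxy)hex-5-en-1-yl]-3-methylcyclopent-2-en-1-one (both ring-C5 epimers), via silyl dienol ether 7 (not isolated)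
Conditions: 6: LiN(iPr)2, THF, −78 °C, then TMSCl; pentane, filter, concentrate at 0 °C; then 5, BF3·OEt2, CH2Cl2, −78 °C; aq. NaHCO3
Reagents that add atoms: none
Why: Mukaiyama aldol addition of the kinetic cross-conjugated silyl dienol ether through ring C5 to the BF3-bound β-silyloxy aldehyde follows the open, dipole-minimised Evans 1,3-anti model and sets C9 (R) anti to C7; both ring-C5 (= C10) epimers are carried on because step 5 re-creates this centre.

Step 5
Reactants: 8 5-[(1R,3R)-1-hydroxy-4,4-dimethyl-3-(triethylsilyloxy)hex-5-en-1-yl]-3-methylcyclopent-2-en-1-one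
Product: 10 (5S)-5-[(1R,3R)-1,3-dihydroxy-4,4-dimethylhex-5-en-1-yl]-3,5-dimethylcyclopent-2-en-1-one, via methylated TES ether 9 (not isolated)
Conditions: LiN(iPr)2 (2.3 equiv), THF, −78 → −40 °C; MeI, −40 → −20 °C; then 1 M aq. HCl, rt
Reagents that add atoms: iodomethane, CI
Why: Fráter–Seebach-type alkylation: the lithium alkoxide–enolate dianion is a rigid six-membered chelate and MeI enters anti to the C8 chain on C9, which sets quaternary C10 (S, methyl anti to the C9 oxygen) from either epimer of 8; the acidic work-up then removes the TES group.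

Step 6
Reactants: 10 (5S)-5-[(1R,3R)-1,3-dihydroxy-4,4-dimethylhex-5-en-1-yl]-3,5-dimethylcyclopent-2-en-1-one; 11 3-methylbutanoyl chloride
Product: 12 (1R,3R)-1-[(1S)-1,4-dimethyl-2-oxocyclopent-3-en-1-yl]-4,4-dimethylhex-5-ene-1,3-diyl bis(3-methylbutanoate)
Conditions: 11 (3 equiv), pyridine, DMAP (0.2 equiv), CH2Cl2, 0 → 40 °C
Reagents that add atoms: none
Why: DMAP-catalysed acyl transfer esterifies both hindered secondary alcohols early, so no protecting-group steps remain, and no stereocentre is touched.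

Step 7
Reactants: 12 (1R,3R)-1-[(1S)-1,4-dimethyl-2-oxocyclopent-3-en-1-yl]-4,4-dimethylhex-5-ene-1,3-diyl bis(3-methylbutanoate)
Product: 14 (1R,3R,5E)-1-[(1S)-1,4-dimethyl-2-oxocyclopent-3-en-1-yl]-4,4-dimethyl-6-(4,4,5,5-tetramethyl-1,3,2-dioxaborolan-2-yl)hex-5-ene-1,3-diyl bis(3-methylbutanoate), via catechol boronate 13 (not isolated)
Conditions: catBCl (2 equiv), Pd2(dba)3 (2.5 mol %), tBuP(3,5-tBu2C6H3)2 (6 mol %), LiOSO2CF3, Cy2NMe, PhCF3, 70 °C; then pinacol, rt
Reagents that add atoms: B-chlorocatecholborane, ClB1Oc2ccccc2O1; pinacol, CC(C)(O)C(C)(C)O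
Why: Boryl-Heck reaction: oxidative addition of B–Cl to zerovalent palladium, insertion placing boron on the terminal carbon and β-hydride elimination give only the E alkenylboronate (no allylic hydrogen, so no chain walking), and diol exchange gives the robust pinacol ester; the carbon that becomes C11 stays that of the substrate.

Step 8
Reactants: 14 (1R,3R,5E)-1-[(1S)-1,4-dimethyl-2-oxocyclopent-3-en-1-yl]-4,4-dimethyl-6-(4,4,5,5-tetramethyl-1,3,2-dioxaborolan-2-yl)hex-5-ene-1,3-diyl bis(3-methylbutanoate)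
Product: 16 (1R,4R,5R,7R,9R,10S,11R)-11-(4,4,5,5-tetramethyl-1,3,2-dioxaborolan-2-yl)-1-(trimethylsilyloxy)-10(11→1)-abeo-longipin-2-ene-7,9-diyl bis(3-methylbutanoate) (boron endo), via silyl dienol ether 15 (not isolated)
Conditions: TMSOTf, Et3N, CH2Cl2, 0 °C; then PhMe (0.01 M), 110 °C
Reagents that add atoms: trimethylsilyl trifluoromethanesulfonate, C[Si](C)(C)OS(=O)(=O)C(F)(F)F
Why: Soft enolisation gives the endocyclic 1-siloxy-5,5-disubstituted cyclopentadiene (no 1,5-hydrogen shift possible) and the intramolecular Diels–Alder reaction closes the norbornene and the seven-membered ring at once: the tether from C10 forces addition to the diene face syn to the chain with C6 exo, the E alkene then puts boron endo on C11, and the nucleophilic diene terminus C4 bonds to the boron-β carbon C5 (the alternative would join neopentyl C5 to the fully substituted C1), so C1, C4, C5 and C11 are all set from C10.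

Step 9
Reactants: 16 (1R,4R,5R,7R,9R,10S,11R)-11-(4,4,5,5-tetramethyl-1,3,2-dioxaborolan-2-yl)-1-(trimethylsilyloxy)-10(11→1)-abeo-longipin-2-ene-7,9-diyl bis(3-methylbutanoate)
Product: 18 (1R,4R,5R,7R,9R,10S,11R)-1,11-dihydroxy-10(11→1)-abeo-longipin-2-ene-7,9-diyl bis(3-methylbutanoate) (11-OH endo), via TMS-ether alcohol 17 (not isolated)
Conditions: NaBO3·4H2O, THF/H2O (1:1), rt; then 1 M aq. citric acid, rt
Reagents that add atoms: sodium perborate tetrahydrate NaBO3·4H2O, [Na+].[O-]OB=O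
Why: Perborate oxidation of the C–B bond (1,2-shift of carbon from boron to oxygen) goes with retention and gives the endo C11 alcohol, and the mildly acidic work-up hydrolyses the tertiary TMS ether.

Step 10
Reactants: 18 (1R,4R,5R,7R,9R,10S,11R)-1,11-dihydroxy-10(11→1)-abeo-longipin-2-ene-7,9-diyl bis(3-methylbutanoate)
Product: 19 (1R,4R,5R,7R,9R,10S,11R)-1-hydroxy-11-(methanesulfonyloxy)-10(11→1)-abeo-longipin-2-ene-7,9-diyl bis(3-methylbutanoate) (mesylate endo)
Conditions: MsCl, Et3N, CH2Cl2, −20 °C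
Reagents that add atoms: methanesulfonyl chloride, CS(Cl)(=O)=O
Why: Selective sulfonylation of the secondary endo alcohol; the bridgehead tertiary alcohol does not react and no stereocentre is touched.

Step 11
Reactants: 19 (1R,4R,5R,7R,9R,10S,11R)-1-hydroxy-11-(methanesulfonyloxy)-10(11→1)-abeo-longipin-2-ene-7,9-diyl bis(3-methylbutanoate)
Product: 20 (4R,5S,7R,9R,10R,11R)-1-oxolongipin-2-ene-7,9-diyl bis(3-methylbutanoate)
Conditions: AlEt3 (3 equiv), CH2Cl2, −78 → 0 °C; aq. KNaC4H4O6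
Reagents that add atoms: none
Why: Proposed new method: a strain-building semipinacol 1,2-shift in which the aluminium alkoxide formed at bridgehead C1 pushes the one-carbon bridge C10 from C1 onto C11 while aluminium pulls the endo mesylate; of the C1 substituents only the C1–C10 bond is antiperiplanar (about 155–160°) to the endo C11–O bond (C1–C2 is gauche and cannot shift in concert), so the shift contracts the C1–C10–C4–C5–C11 cyclopentane to the cyclobutane, expands the cyclopentene to the cyclohexenone, inverts C11 and keeps C4, C5, C7, C9 and C10; the new C=O bond and enone conjugation (roughly 25–30 kcal/mol) outweigh the extra strain of a pinane over a bornane skeleton (roughly 15 kcal/mol); the closest known reactions are the organoaluminium-promoted pinacol-type rearrangement of 2-mesyloxy alcohols (Suzuki–Tsuchihashi) and the quasi-Favorskii ring contraction, which also builds cyclobutanes against strain, but a bornane-to-pinane bridge shift of a 1-hydroxy-2-endo-sulfonate has not been shown.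

**Compound list**

1 | propane-1,3-diol | OCCCO | starting material
2 | 3-methylbuta-1,2-diene (1,1-dimethylallene) | CC(C)=C=C | starting material
3 | (3R)-4,4-dimethylhex-5-ene-1,3-diol | OCC[C@@H](O)C(C)(C)C=C | intermediate
4 | (3R)-4,4-dimethyl-1,3-bis(triethylsilyloxy)hex-5-ene | CC[Si](CC)(CC)OCC[C@@H](O[Si](CC)(CC)CC)C(C)(C)C=C | intermediate
5 | (3R)-4,4-dimethyl-3-(triethylsilyloxy)hex-5-enal | O=CC[C@@H](O[Si](CC)(CC)CC)C(C)(C)C=C | intermediate
6 | 3-methylcyclopent-2-en-1-one | CC1=CC(=O)CC1 | starting material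
7 | 1-methyl-3-(trimethylsilyloxy)cyclopenta-1,3-diene | CC1=CC(O[Si](C)(C)C)=CC1 | intermediate
8 | 5-[(1R,3R)-1-hydroxy-4,4-dimethyl-3-(triethylsilyloxy)hex-5-en-1-yl]-3-methylcyclopent-2-en-1-one (ring C5 unassigned, both epimers) | CC1=CC(=O)C(C1)[C@H](O)C[C@@H](O[Si](CC)(CC)CC)C(C)(C)C=C | intermediate
9 | (5S)-5-[(1R,3R)-1-hydroxy-4,4-dimethyl-3-(triethylsilyloxy)hex-5-en-1-yl]-3,5-dimethylcyclopent-2-en-1-one | O=C1C=C(C)C[C@@]1(C)[C@H](O)C[C@@H](O[Si](CC)(CC)CC)C(C)(C)C=C | intermediate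
10 | (5S)-5-[(1R,3R)-1,3-dihydroxy-4,4-dimethylhex-5-en-1-yl]-3,5-dimethylcyclopent-2-en-1-one | O=C1C=C(C)C[C@@]1(C)[C@H](O)C[C@@H](O)C(C)(C)C=C | intermediate
11 | 3-methylbutanoyl chloride | CC(C)CC(Cl)=O | starting material
12 | (1R,3R)-1-[(1S)-1,4-dimethyl-2-oxocyclopent-3-en-1-yl]-4,4-dimethylhex-5-ene-1,3-diyl bis(3-methylbutanoate) | O=C1C=C(C)C[C@@]1(C)[C@H](OC(=O)CC(C)C)C[C@@H](OC(=O)CC(C)C)C(C)(C)C=C | intermediate
13 | (1R,3R,5E)-6-(1,3,2-benzodioxaborol-2-yl)-1-[(1S)-1,4-dimethyl-2-oxocyclopent-3-en-1-yl]-4,4-dimethylhex-5-ene-1,3-diyl bis(3-methylbutanoate) | O=C1C=C(C)C[C@@]1(C)[C@H](OC(=O)CC(C)C)C[C@@H](OC(=O)CC(C)C)C(C)(C)/C=C/B1Oc2ccccc2O1 | intermediate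
14 | (1R,3R,5E)-1-[(1S)-1,4-dimethyl-2-oxocyclopent-3-en-1-yl]-4,4-dimethyl-6-(4,4,5,5-tetramethyl-1,3,2-dioxaborolan-2-yl)hex-5-ene-1,3-diyl bis(3-methylbutanoate) | O=C1C=C(C)C[C@@]1(C)[C@H](OC(=O)CC(C)C)C[C@@H](OC(=O)CC(C)C)C(C)(C)/C=C/B1OC(C)(C)C(C)(C)O1 | intermediate
15 | (1R,3R,5E)-1-[(1S)-1,3-dimethyl-5-(trimethylsilyloxy)cyclopenta-2,4-dien-1-yl]-4,4-dimethyl-6-(4,4,5,5-tetramethyl-1,3,2-dioxaborolan-2-yl)hex-5-ene-1,3-diyl bis(3-methylbutanoate) | C[Si](C)(C)OC1=CC(C)=C[C@@]1(C)[C@H](OC(=O)CC(C)C)C[C@@H](OC(=O)CC(C)C)C(C)(C)/C=C/B1OC(C)(C)C(C)(C)O1 | intermediate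
16 | (1R,4R,5R,7R,9R,10S,11R)-11-(4,4,5,5-tetramethyl-1,3,2-dioxaborolan-2-yl)-1-(trimethylsilyloxy)-10(11→1)-abeo-longipin-2-ene-7,9-diyl bis(3-methylbutanoate); norbornene C1/C2=C3/C4/C5/C11 with bridge C10, boron endo, 10-methyl syn to C2=C3 | CC1=C[C@]2(O[Si](C)(C)C)[C@H](B3OC(C)(C)C(C)(C)O3)[C@@H]4[C@H]1[C@@]2(C)[C@H](OC(=O)CC(C)C)C[C@@H](OC(=O)CC(C)C)C4(C)C | intermediate
17 | (1R,4R,5R,7R,9R,10S,11R)-11-hydroxy-1-(trimethylsilyloxy)-10(11→1)-abeo-longipin-2-ene-7,9-diyl bis(3-methylbutanoate) (11-OH endo) | CC1=C[C@]2(O[Si](C)(C)C)[C@H](O)[C@@H]3[C@H]1[C@@]2(C)[C@H](OC(=O)CC(C)C)C[C@@H](OC(=O)CC(C)C)C3(C)C | intermediate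
18 | (1R,4R,5R,7R,9R,10S,11R)-1,11-dihydroxy-10(11→1)-abeo-longipin-2-ene-7,9-diyl bis(3-methylbutanoate) (11-OH endo) | CC1=C[C@]2(O)[C@H](O)[C@@H]3[C@H]1[C@@]2(C)[C@H](OC(=O)CC(C)C)C[C@@H](OC(=O)CC(C)C)C3(C)C | intermediate
19 | (1R,4R,5R,7R,9R,10S,11R)-1-hydroxy-11-(methanesulfonyloxy)-10(11→1)-abeo-longipin-2-ene-7,9-diyl bis(3-methylbutanoate) (mesylate endo) | CC1=C[C@]2(O)[C@H](OS(C)(=O)=O)[C@@H]3[C@H]1[C@@]2(C)[C@H](OC(=O)CC(C)C)C[C@@H](OC(=O)CC(C)C)C3(C)C | intermediate
20 | (4R,5S,7R,9R,10R,11R)-1-oxolongipin-2-ene-7,9-diyl bis(3-methylbutanoate) (CNP0192813.1) | CC1=CC(=O)[C@@H]2[C@@H]3[C@H]1[C@@]2(C)[C@H](OC(=O)CC(C)C)C[C@@H](OC(=O)CC(C)C)C3(C)C | target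

**Totals and risks**

Total steps: 11. Longest linear sequence: 11 steps (1 and 2 to 20; 6 and 11 enter as bought materials).

Three steps most likely to fail:

Step 7 (boryl-Heck on a hindered alkene next to an enone and two esters). The fallback sets out from 12 and comes back at 14. Ozonolysis of the terminal vinyl group (O3, CH2Cl2/MeOH, −78 °C, then Me2S; the electron-poor enone C=C reacts more slowly) gives (1R,3R)-1-[(1S)-1,4-dimethyl-2-oxocyclopent-3-en-1-yl]-4,4-dimethyl-5-oxopentane-1,3-diyl bis(3-methylbutanoate) F1. Takai iodo-olefination (CHI3, CrCl2, THF, 0 °C) gives the (E)-vinyl iodide (1R,3R,5E)-1-[(1S)-1,4-dimethyl-2-oxocyclopent-3-en-1-yl]-6-iodo-4,4-dimethylhex-5-ene-1,3-diyl bis(3-methylbutanoate) F2. Miyaura borylation (B2pin2, PdCl2(dppf), KOPh, PhMe, 50 °C) then gives 14.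

Step 8 (intramolecular Diels–Alder: weakly activated, hindered dienophile; regiochemistry rests on sterics and a modest electronic bias). The fallback sets out from 14 and comes back at 18, replacing the thermal cycloaddition by an anionic, stepwise annulation. KN(SiMe3)2 (1.05 equiv, THF, −78 → 0 °C) removes a ring C4 proton to give the potassium dienolate F3. Its C4 adds to the boron-substituted alkene (the carbanion is stabilised by boron) and the carbanion closes onto C1 to give the potassium bridgehead alkoxide of the cycloadduct F4, in which boron is expected endo, away from the C10 substituent (to be checked). Oxidative work-up (NaBO3·4H2O, THF/H2O) gives 18 directly.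

Step 11 (the proposed new step: the C1–C2 vinyl bond could shift instead if the reaction becomes cation-like, or the strain could stop the shift). The fallback uses known reaction types only, sets out from 12 and comes back at 20; it replaces the sulfonate by dinitrogen as the leaving group. E-selective nitration of the vinyl group (AgNO2, TEMPO, 4 Å sieves, ClCH2CH2Cl, 70 °C) gives the nitroalkene (1R,3R,5E)-1-[(1S)-1,4-dimethyl-2-oxocyclopent-3-en-1-yl]-4,4-dimethyl-6-nitrohex-5-ene-1,3-diyl bis(3-methylbutanoate) F5. TMSOTf/Et3N gives its silyl dienol ether F6, which undergoes the same tether-controlled intramolecular Diels–Alder reaction at 25–60 °C (nitro endo on C11, next to the siloxy-bearing C1) to the nitro adduct F7. Zn/AcOH reduces the nitro group with retention and the work-up removes the TMS group, giving the endo amino alcohol F8. NaNO2 in aq. AcOH at 0 °C then brings about the deaminative semipinacol (Tiffeneau–Demjanov-type) shift of C10, the bond anti to the departing N2, to give 20.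

**Further compounds**

F1 | step 7 | (1R,3R)-1-[(1S)-1,4-dimethyl-2-oxocyclopent-3-en-1-yl]-4,4-dimethyl-5-oxopentane-1,3-diyl bis(3-methylbutanoate) | O=C1C=C(C)C[C@@]1(C)[C@H](OC(=O)CC(C)C)C[C@@H](OC(=O)CC(C)C)C(C)(C)C=O
F2 | step 7 | (1R,3R,5E)-1-[(1S)-1,4-dimethyl-2-oxocyclopent-3-en-1-yl]-6-iodo-4,4-dimethylhex-5-ene-1,3-diyl bis(3-methylbutanoate) | O=C1C=C(C)C[C@@]1(C)[C@H](OC(=O)CC(C)C)C[C@@H](OC(=O)CC(C)C)C(C)(C)/C=C/I
F3 | step 8 | potassium dienolate of 14 (potassium (5S)-3,5-dimethyl-5-substituted cyclopenta-1,3-dien-1-olate) | [K+].[O-]C1=CC(C)=C[C@@]1(C)[C@H](OC(=O)CC(C)C)C[C@@H](OC(=O)CC(C)C)C(C)(C)/C=C/B1OC(C)(C)C(C)(C)O1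
F4 | step 8 | potassium (1R,4R,5R,7R,9R,10S,11R)-7,9-bis(3-methylbutanoyloxy)-11-(4,4,5,5-tetramethyl-1,3,2-dioxaborolan-2-yl)-10(11→1)-abeo-longipin-2-en-1-olate (boron endo) | [K+].CC1=C[C@]2([O-])[C@H](B3OC(C)(C)C(C)(C)O3)[C@@H]4[C@H]1[C@@]2(C)[C@H](OC(=O)CC(C)C)C[C@@H](OC(=O)CC(C)C)C4(C)C
F5 | step 11 | (1R,3R,5E)-1-[(1S)-1,4-dimethyl-2-oxocyclopent-3-en-1-yl]-4,4-dimethyl-6-nitrohex-5-ene-1,3-diyl bis(3-methylbutanoate) | O=C1C=C(C)C[C@@]1(C)[C@H](OC(=O)CC(C)C)C[C@@H](OC(=O)CC(C)C)C(C)(C)/C=C/[N+](=O)[O-]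
F6 | step 11 | (1R,3R,5E)-1-[(1S)-1,3-dimethyl-5-(trimethylsilyloxy)cyclopenta-2,4-dien-1-yl]-4,4-dimethyl-6-nitrohex-5-ene-1,3-diyl bis(3-methylbutanoate) | C[Si](C)(C)OC1=CC(C)=C[C@@]1(C)[C@H](OC(=O)CC(C)C)C[C@@H](OC(=O)CC(C)C)C(C)(C)/C=C/[N+](=O)[O-]
F7 | step 11 | (1R,4R,5R,7R,9R,10S,11R)-11-nitro-1-(trimethylsilyloxy)-10(11→1)-abeo-longipin-2-ene-7,9-diyl bis(3-methylbutanoate) (nitro endo) | CC1=C[C@]2(O[Si](C)(C)C)[C@H]([N+](=O)[O-])[C@@H]3[C@H]1[C@@]2(C)[C@H](OC(=O)CC(C)C)C[C@@H](OC(=O)CC(C)C)C3(C)C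
F8 | step 11 | (1R,4R,5R,7R,9R,10S,11R)-11-amino-1-hydroxy-10(11→1)-abeo-longipin-2-ene-7,9-diyl bis(3-methylbutanoate) (amino endo) | CC1=C[C@]2(O)[C@H](N)[C@@H]3[C@H]1[C@@]2(C)[C@H](OC(=O)CC(C)C)C[C@@H](OC(=O)CC(C)C)C3(C)C
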